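**Retrosynthetic overview**

1. The target is reached by hydrogenolysis of its 7,4'-di-O-benzyl ether. That ether is cut at C4–C(aryl) and at O1–C2 into the acylphloroglucinol and a racemic, acyclic 1,3-diarylallyl alcohol, and both bonds are made in one flask.
2. Enabling feature: C2 and C4 are both benzylic and are joined through C3, and ring A carries O1 ortho and O7 para to C4a. The C2–C3–C4 unit of the allyl alcohol therefore ionises to an allyl cation (ring A o-quinone methide) with the phenol oxygen O1 placed for six-membered closure onto C2. After closure, the C3=C4 styrene bond of the chromene is protonated at C3 to a C4 cation stabilised by the same two oxygens.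
3. Stereochemistry: C2 (S) comes from a chiral counter-anion in an enantioconvergent O1–C2 closure. C4 (R, trans to the C2 aryl group) comes from axial capture of the cyclic cation by the acylphloroglucinol, whose two free ring positions are equivalent.
4. The allyl alcohol comes from a salicylaldehyde and an acetophenone (Claisen–Schmidt condensation, Luche reduction); the acylphloroglucinol comes from phloroglucinol and 9-phenylnonanoic acid (Friedel–Crafts acylation).
5. Ring order: rings A and B, the phloroglucinol ring and the terminal phenyl ring are bought; the pyran ring C is the only ring formed, in step 4.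

Key step: step 4

Remark: 9-phenylnonanoic acid is taken to be purchasable.
Remark: in step 4, the catalyst enantiomer that delivers the 2S chromene is the one used.

**Route**

Step 1
Reactants: 1 phloroglucinol (benzene-1,3,5-triol); 2 9-phenylnonanoic acid
Product: 3 9-phenyl-1-(2,4,6-trihydroxyphenyl)nonan-1-one
Conditions: BF3·OEt2 (promoter and solvent), 90 °C; then aq. NaOAc, rt
Reagents that add atoms: none
Why: Friedel–Crafts C-acylation of the threefold-symmetric, highly activated triol by the BF3-activated carboxylic acid should give a single regioisomer, since the first acyl group deactivates the ring against a second one and the unactivated terminal phenyl ring of 2 cannot compete.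

Step 2
Reactants: 4 4-(benzyloxy)-2-hydroxybenzaldehyde; 5 1-[4-(benzyloxy)phenyl]ethan-1-one
Product: 6 (E)-3-[4-(benzyloxy)-2-hydroxyphenyl]-1-[4-(benzyloxy)phenyl]prop-2-en-1-one
Conditions: KOH (aq., excess), EtOH, rt; then AcOH to pH 6
Reagents that add atoms: none
Why: Claisen–Schmidt (crossed aldol) condensation in which only 5 can enolise and only 4 offers an aldehyde, the E1cB dehydration giving the conjugated E enone under thermodynamic control while the benzyl ethers are inert to hydroxide.

Step 3
Reactants: 6 (E)-3-[4-(benzyloxy)-2-hydroxyphenyl]-1-[4-(benzyloxy)phenyl]prop-2-en-1-one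
Product: 7 rac-(E)-3-[4-(benzyloxy)-2-hydroxyphenyl]-1-[4-(benzyloxy)phenyl]prop-2-en-1-ol
Conditions: NaBH4, CeCl3·7H2O, MeOH/THF, −40 °C; pH 7 phosphate buffer; Et3N-washed silica
Reagents that add atoms: none
Why: Luche reduction delivers hydride 1,2 to the cerium-activated carbonyl group of the enone, whose electron-rich β-aryl group further disfavours 1,4-addition; the new carbinol centre is left racemic on purpose because step 4 erases it.

Step 4
Reactants: 7 rac-(E)-3-[4-(benzyloxy)-2-hydroxyphenyl]-1-[4-(benzyloxy)phenyl]prop-2-en-1-ol; 3 9-phenyl-1-(2,4,6-trihydroxyphenyl)nonan-1-one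
Product: 10 1-{3-[(2S,4R)-7-(benzyloxy)-2-[4-(benzyloxy)phenyl]-3,4-dihydro-2H-chromen-4-yl]-2,4,6-trihydroxyphenyl}-9-phenylnonan-1-one, via ring A o-quinone methide 8 (not isolated), via (2S)-chromene 9 (not isolated)
Conditions: 3,3'-bis(9-phenanthryl)-H8-BINOL N-triflylphosphoramide (10 mol %, the enantiomer that leads to the 2S series), toluene, −78 °C; then 3 (3 equiv) in CH2Cl2/MeNO2, −78 → −20 °C; Et3N quench
Reagents that add atoms: none
Why: Proposed new method: the strong chiral acid ionises racemic 7 with loss of water to the ring A o-quinone methide 8, held in O-protonated form as a contact ion pair with the chiral phosphoramide anion, and O1 closes on C2 to give chromene 9 (ring C, 6-endo-trig attack on the allyl cation terminus, equivalent to an oxa-6π electrocyclisation of s-cis 8); the same acid then protonates the 2,4-dioxygenated styrene bond of 9 at C3, and the resulting C4 benzylic cation is captured by a ring CH carbon of 3 in a Friedel–Crafts alkylation. The closest known reaction types are the chiral N-triflylphosphoramide-catalysed asymmetric intramolecular allylic etherification of ortho-(3-hydroxyallyl)phenols to 2-substituted 2H-chromenes and the acid-mediated, trans-selective C4 arylation of flavan-4-yl cations by acylphloroglucinols; what is new is their relay in one flask with the chromene, not a flavan-4-ol, as the cation source. C2 (S) is set by the chiral counter-anion in an enantioconvergent closure that erases the carbinol centre of 7. C4 (R) is set by the substrate: with the C2 aryl group equatorial on the half-chair cation, 3 enters axially past the small axial C2–H, which puts the two aryl groups trans. The step needs ring closure before arylation, arylation at C4 and not at C2, C- over O-alkylation and mono-alkylation of 3: these are secured by the free ortho phenol of ring A placed for six-membered closure (intramolecular and complete at −78 °C before 3 is added), by the fact that in 9 only C4 can become cationic on protonation, by the reversibility of O-alkylation under acid, and by the two equivalent ring CH positions of 3 used in excess. Enantiopurity rests on keeping the second stage cold enough that C3 protonation outruns re-ionisation of the C2–O1 bond of 9.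

Step 5
Reactants: 10 1-{3-[(2S,4R)-7-(benzyloxy)-2-[4-(benzyloxy)phenyl]-3,4-dihydro-2H-chromen-4-yl]-2,4,6-trihydroxyphenyl}-9-phenylnonan-1-one
Product: 11 (+)-myristinin D
Conditions: H2 (1 atm), Pd/C (10 wt % Pd), EtOAc/MeOH, rt
Reagents that add atoms: none
Why: Catalytic hydrogenolysis of the two primary benzyl aryl ethers should be faster than cleavage of the cyclic secondary benzylic C2–O1 ether or reduction of the hydrogen-bonded aryl ketone, and it touches neither stereocentre.

**Compound list**

1 | phloroglucinol (benzene-1,3,5-triol) | Oc1cc(O)cc(O)c1 | starting material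
2 | 9-phenylnonanoic acid | OC(=O)CCCCCCCCc1ccccc1 | starting material
3 | 9-phenyl-1-(2,4,6-trihydroxyphenyl)nonan-1-one | O=C(CCCCCCCCc1ccccc1)c1c(O)cc(O)cc1O | intermediate
4 | 4-(benzyloxy)-2-hydroxybenzaldehyde | O=Cc1ccc(OCc2ccccc2)cc1O | starting material
5 | 1-[4-(benzyloxy)phenyl]ethan-1-one | CC(=O)c1ccc(OCc2ccccc2)cc1 | starting material
6 | (E)-3-[4-(benzyloxy)-2-hydroxyphenyl]-1-[4-(benzyloxy)phenyl]prop-2-en-1-one | O=C(/C=C/c1ccc(OCc2ccccc2)cc1O)c1ccc(OCc2ccccc2)cc1 | intermediate
7 | rac-(E)-3-[4-(benzyloxy)-2-hydroxyphenyl]-1-[4-(benzyloxy)phenyl]prop-2-en-1-ol (racemic at the carbinol carbon) | OC(/C=C/c1ccc(OCc2ccccc2)cc1O)c1ccc(OCc2ccccc2)cc1 | intermediate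
8 | ring A o-quinone methide, (6Z)-3-(benzyloxy)-6-{(E)-3-[4-(benzyloxy)phenyl]prop-2-en-1-ylidene}cyclohexa-2,4-dien-1-one (not isolated, step 4; present as its O-protonated ion pair with the catalyst anion) | O=C1C=C(OCc2ccccc2)C=C/C1=C/C=C/c1ccc(OCc2ccccc2)cc1 | intermediate
9 | (2S)-7-(benzyloxy)-2-[4-(benzyloxy)phenyl]-2H-chromene (not isolated, step 4) | C1=C[C@@H](c2ccc(OCc3ccccc3)cc2)Oc2cc(OCc3ccccc3)ccc21 | intermediate
10 | 1-{3-[(2S,4R)-7-(benzyloxy)-2-[4-(benzyloxy)phenyl]-3,4-dihydro-2H-chromen-4-yl]-2,4,6-trihydroxyphenyl}-9-phenylnonan-1-one (2,4-trans) | O=C(CCCCCCCCc1ccccc1)c1c(O)cc(O)c([C@@H]2C[C@@H](c3ccc(OCc4ccccc4)cc3)Oc3cc(OCc4ccccc4)ccc32)c1O | intermediate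
11 | (+)-myristinin D, 1-{3-[(2S,4R)-7-hydroxy-2-(4-hydroxyphenyl)-3,4-dihydro-2H-chromen-4-yl]-2,4,6-trihydroxyphenyl}-9-phenylnonan-1-one | O=C(CCCCCCCCc1ccccc1)c1c(O)cc(O)c([C@@H]2C[C@@H](c3ccc(O)cc3)Oc3cc(O)ccc32)c1O | target

**Step count and risks**

Total step count: 5. Longest linear sequence: 4 steps (steps 2 to 5); step 1 makes the second fragment.

Steps most likely to fail:

1. Step 4 (Proposed new method). In the second stage, chromene 9 may re-ionise at C2–O1 under the acid, which would cause loss of enantiopurity and open-chain capture of 3. It may also be consumed by its own C4 cation, through oligomerisation or hydride transfer, faster than 3 captures that cation. The fallback uses known chemistry; it sets out from 7 and comes back at 10. Only the first stage is run (the same chiral acid, toluene, −78 °C, cold Et3N quench), which is the known asymmetric allylic etherification, and 9 is isolated. The C3=C4 bond is then hydrated under neutral Mukaiyama conditions (Co(acac)2, PhSiH3, O2, iPrOH/THF), where the C2–O1 bond is inert and the benzylic C4 radical fixes the regiochemistry, to give (2S)-7-(benzyloxy)-2-[4-(benzyloxy)phenyl]-3,4-dihydro-2H-chromen-4-ol F1 as a mixture of C4 epimers. F1 is ionised with TFA in CH2Cl2 at 0 °C in the presence of 3, the known Friedel–Crafts arylation of flavan-4-ols. Both C4 epimers should converge through the same cation on the trans product 10.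

2. Step 3. The doubly activated allylic alcohol may close to racemic chromene or exchange with methanol during the quench and on silica, and some hydride may add 1,4. The fallback sets out from 6 and comes back at 7. The phenol is silylated (TBSCl, imidazole, DMF) to (E)-1-[4-(benzyloxy)phenyl]-3-{4-(benzyloxy)-2-[(tert-butyldimethylsilyl)oxy]phenyl}prop-2-en-1-one F2. Luche reduction then gives rac-(E)-1-[4-(benzyloxy)phenyl]-3-{4-(benzyloxy)-2-[(tert-butyldimethylsilyl)oxy]phenyl}prop-2-en-1-ol F3, which cannot ring-close and can be purified and stored. The phenol is freed with TBAF buffered with AcOH in THF at −20 °C just before use, and crude 7 is taken into step 4 after a neutral aqueous work-up without chromatography.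

3. Step 5. Hydrogenolytic opening of ring C at the benzylic C2–O1 bond, or reduction of the aryl ketone, may compete with O-debenzylation. The fallback sets out from 10 and comes back at 11. It is a non-reductive Lewis-acid dealkylation with BCl3 and pentamethylbenzene as cation scavenger in CH2Cl2 at −78 °C, followed by a methanol quench. It passes through no new intermediate (F0: none).

**Further compounds**

F1 | step 4 | (2S)-7-(benzyloxy)-2-[4-(benzyloxy)phenyl]-3,4-dihydro-2H-chromen-4-ol (both C4 epimers) | OC1C[C@@H](c2ccc(OCc3ccccc3)cc2)Oc2cc(OCc3ccccc3)ccc21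
F2 | step 3 | (E)-1-[4-(benzyloxy)phenyl]-3-{4-(benzyloxy)-2-[(tert-butyldimethylsilyl)oxy]phenyl}prop-2-en-1-one | O=C(/C=C/c1ccc(OCc2ccccc2)cc1O[Si](C)(C)C(C)(C)C)c1ccc(OCc2ccccc2)cc1
F3 | step 3 | rac-(E)-1-[4-(benzyloxy)phenyl]-3-{4-(benzyloxy)-2-[(tert-butyldimethylsilyl)oxy]phenyl}prop-2-en-1-ol | OC(/C=C/c1ccc(OCc2ccccc2)cc1O[Si](C)(C)C(C)(C)C)c1ccc(OCc2ccccc2)cc1
F0 | step 5 | none | none
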